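The earlier runs and the new flask were computed from invented constants; the scatter is artificial.

A first-order loss has an invariant: the fraction lost per hour does not depend on how much is there.

| flask | starting material | enzyme | remark | time |
|---|---|---|---|---|
| alpha | 0.29 M (fed, over 2.0 h) | 20 µM | run made earlier |  |
| delta | 1.3 M (fed, over 2.0 h) | 20 µM | run made earlier |  |
| theta | 0.20 M (fed, over 2.0 h) | 11 µM | run made earlier |  |
| north-east | 0.20 M (fed, over 2.0 h) | 20 µM |  | 8.0 h |
| east | 0.80 M | 6.0 µM | everything together at the start | 8.0 h |

| run | time / h | target / % | starting material / % |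
|---|---|---|---|
| alpha | 0.500 | 15.8 | 8.3 |
| alpha | 1.50 | 34.4 | 36.8 |
| alpha | 3.00 | 39.9 | 46.6 |
| alpha | 4.00 | 46.4 | 35.0 |
| alpha | 6.00 | 65.9 | 0 |
| alpha | 8.00 | 50.2 | 0 |
| delta | 0.667 | 1.0 | 31.9 |
| delta | 1.00 | 1.7 | 47.3 |
| delta | 2.00 | 2.2 | 97.4 |
| delta | 3.00 | 2.0 | 97.0 |
| delta | 5.00 | 1.2 | 96.5 |
| delta | 8.00 | 1.9 | 94.2 |
| theta | 0.667 | 15.8 | 16.2 |
| theta | 1.33 | 26.0 | 37.5 |
| theta | 2.50 | 33.7 | 59.5 |
| theta | 4.00 | 40.8 | 42.2 |
| theta | 8.00 | 52.8 | 0 |

(each reading ± 0.5 percentage points)

- percentages count the whole charge, also what has not yet gone in

- which one finishes higher in amount of target, in percent of the starting material charged ("neither" within 2 percentage points) (north-east / east / neither)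
- amount of target at the end, in percent of the starting material charged, north-east
- amount of target at the end, in percent of the starting material charged, east

Alpha reads 0% starting material at 6.00 h, and its target then falls from 65.9% to 50.2% by 8.00 h. I take that fall as first-order and get 0.136 h⁻¹, the target's loss constant. It is a reading and carries the scatter of its two points.

Survival depends on age, so I need to know when the target was made. North-east's feed brings 0.100 M h⁻¹. Alpha, with the same enzyme, used up 0.0969 M h⁻¹ in its first 0.500 h. I take the enzyme in north-east to keep about pace, so I let target form as the feed arrives, on average at 1.00 h. At 8.0 h I put its mean age at 7.00 h, and I reckon 38.6% for north-east.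

Delta's target reads 1.9% at 8.00 h. I assume making equals losing there, so I put the making rate at the loss constant times that level: 0.00336 M h⁻¹ at 1.22 M of starting material. Alpha used 0.0336 M h⁻¹ at 0.118 M, about ten times delta's rate. So, between these two levels, I read the rate as falling with one over the starting material (substrate inhibition).

Taking the rate as proportional to enzyme and scaling to east's starting material, I put making in east at 0.00154 M h⁻¹. Set against the same loss over 8.0 h, that gives 0.940% for east.

The forecast names north-east, with 38% there and 1.4% in east, and says the feed “barely exceeds the peak rate”; my east figure is lower.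

North-east gives 38.2% and east 1.02%, so north-east finishes higher. East's target has moved by 5 points once its starting material is down at 0.333 M or its enzyme up at 33.6 µM, each moved alone. North-east holds 66.9% target at 4.00 h, and the loss constant carries that to 38.8% at 8.00 h.

    starting material + enzyme → target + enzyme, rate k1*[starting material]*[enzyme]/(1 + ([starting material]/Km1) + ([starting material]/Ksi1)^2) (24.0 mM, 16.0 mM, k = 8.80 × 10⁵ M⁻¹ h⁻¹)
    2 starting material → self-condensation product (k = 0.00120 M⁻¹ h⁻¹)
    target → over-reaction product (k = 0.140 h⁻¹)

For the same north-east flask read at 3.0 h, I put the mean target age at 2.00 h, so the loss constant gives 76.2%. That flask holds 76.9%.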